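**Retrosynthetic overview** (labdane numbering: decalin C1–C10, side chain C11–C16, C17 on C8, C18/C19 on C4, C20 on C10)
1. Endgame: the C3 acetate, the 8α-methyl configuration and the spiro-butanolide are installed last; the butanolide comes from C13–C16 bond formation (hydroxymethyl radical onto a C13=C14 ylidene acetate), which leads back to a C13 lactone carbonyl in tricycle 18.
2. Key disconnection: C5–C10 and C8–C9 of ring B, formed together in an intramolecular polar [4+2] of a 6-benzyloxy-7-silyloxy diene (C5=C6–C7=C8) with the exocyclic C9=C10 alkene of a 5-ylidene-2(5H)-furanone; rings A and B and the centres C5, C8, C9 and C10 arise at once.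
3. Enabling feature: ring B is a cyclohexanone whose C6/C7 acyloin is a masked C6=C7 enediol (a cyclohexene retron), C5–C10 is the bond shared with ring A, and C9 is the spiro carbon carrying the oxygen of the five-membered ring; C13 can therefore serve as a lactone carbonyl that activates C9=C10 through C11=C12.
4. The triene is assembled linearly: reverse prenylation (C3), alkyne formylation and acetate aldol (C11–C13), alkene cleavage and Horner–Wadsworth–Emmons olefination (diene half), anti iodolactonisation and Negishi methylation (Z tetrasubstituted dienophile).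
5. Ring order: furanone ring (step 10), rings A and B together (step 14), then the butanolide (step 18); the oxolane is the original furanone ring.

Key step: step 14

Remark: pent-4-yn-1-ol, benzyl chloromethyl ether and triethyl phosphite are taken as commercial; the carbinol centre made in step 7 is carried as an epimer mixture because step 12 removes it.

**Step 1**
Reactants: 1 benzyl chloromethyl ether; 2 triethyl phosphite
Product: 3 diethyl [(benzyloxy)methyl]phosphonate
Conditions: neat, 150 °C, EtCl distilled off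
Reagents that add atoms: none
Why: Michaelis–Arbuzov reaction of a reactive α-chloro ether; no stereocentre is formed.

**Step 2**
Reactants: 3 diethyl [(benzyloxy)methyl]phosphonate
Product: 4 diethyl [1-(benzyloxy)-2-oxobutyl]phosphonate (racemic)
Conditions: LiN(i-Pr)2 (2.1 equiv), THF, −78 °C; EtC(O)N(OMe)Me; 1 M HCl
Reagents that add atoms: N-methoxy-N-methylpropanamide, CCC(=O)N(C)OC
Why: C-acylation of the α-lithiated phosphonate by a Weinreb amide, which cannot over-add; the new centre is racemic and becomes sp2 in step 9.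

**Step 3**
Reactants: 5 pent-4-yn-1-ol
Product: 6 pent-4-ynal
Conditions: TEMPO (10 mol %), PhI(OAc)2, CH2Cl2, rt; used as a solution
Reagents that add atoms: none
Why: oxoammonium-mediated oxidation of a primary alcohol stops at the aldehyde.

**Step 4**
Reactants: 6 pent-4-ynal
Product: 7 (S)-3,3-dimethyloct-1-en-7-yn-4-ol
Conditions: (+)-Ipc2BH [from (−)-α-pinene], 3-methylbuta-1,2-diene, THF, −25 → 0 °C; then 6, −78 °C; NaOH, H2O2
Reagents that add atoms: 3-methylbuta-1,2-diene, CC(C)=C=C
Why: allylboration through a chair (Zimmerman–Traxler) transition state in which the γ,γ-dimethylallyl borane reacts at its substituted terminus (reverse prenylation); the isopinocampheyl groups from (−)-α-pinene should direct attack to the re face and set the S carbinol (C3).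

**Step 5**
Reactants: 7 (S)-3,3-dimethyloct-1-en-7-yn-4-ol
Product: 8 (S)-4-(benzyloxy)-3,3-dimethyloct-1-en-7-yne
Conditions: NaH, BnBr, Bu4NI (cat.), THF, 0 °C → rt
Reagents that add atoms: benzyl bromide, BrCc1ccccc1
Why: Williamson etherification of the alkoxide; the stereocentre is not touched.

**Step 6**
Reactants: 8 (S)-4-(benzyloxy)-3,3-dimethyloct-1-en-7-yne
Product: 9 (S)-6-(benzyloxy)-7,7-dimethylnon-8-en-2-ynal
Conditions: n-BuLi, THF, −78 °C; DMF; inverse quench into aq. NH4Cl
Reagents that add atoms: N,N-dimethylformamide, CN(C)C=O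
Why: formylation of the lithium acetylide with DMF; the hemiaminal alkoxide releases the ynal only on buffered work-up.

**Step 7**
Reactants: 9 (S)-6-(benzyloxy)-7,7-dimethylnon-8-en-2-ynal
Product: 10 (8S)-8-(benzyloxy)-3-hydroxy-9,9-dimethylundec-10-en-4-ynoic acid (C3 epimers)
Conditions: LiN(i-Pr)2, Me3SiOAc, THF, −78 °C; then 9; 1 M HCl work-up
Reagents that add atoms: trimethylsilyl acetate, CC(=O)O[Si](C)(C)C
Why: aldol addition of the lithium enolate of trimethylsilyl acetate (an acetic acid enolate equivalent) to the non-enolisable ynal, the silyl ester being cleaved on work-up; the new carbinol centre is uncontrolled and is removed in step 12.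

**Step 8**
Reactants: 10 (8S)-8-(benzyloxy)-3-hydroxy-9,9-dimethylundec-10-en-4-ynoic acid
Product: 11 (8S)-8-(benzyloxy)-3-hydroxy-9,9-dimethyl-10-oxodec-4-ynoic acid (C3 epimers)
Conditions: OsO4 (2 mol %), NaIO4, 2,6-lutidine, dioxane/H2O, rt
Reagents that add atoms: sodium periodate (oxygen donor by way of OsO4), [Na+].[O-]I(=O)(=O)=O
Why: Lemieux–Johnson cleavage; OsO4 dihydroxylates the monosubstituted alkene far faster than the alkyne, and the resulting C5 aldehyde has no α-hydrogen, so it can neither epimerise nor eliminate.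

**Step 9**
Reactants: 11 (8S)-8-(benzyloxy)-3-hydroxy-9,9-dimethyl-10-oxodec-4-ynoic acid; 4 diethyl [1-(benzyloxy)-2-oxobutyl]phosphonate
Product: 12 (8S,10Z)-8,11-bis(benzyloxy)-3-hydroxy-9,9-dimethyl-12-oxotetradec-10-en-4-ynoic acid (C3 epimers)
Conditions: LiCl, DBU (3.5 equiv), MeCN, 0 °C → rt; acidic work-up
Reagents that add atoms: none
Why: Horner–Wadsworth–Emmons olefination under LiCl/amine conditions, which tolerate the carboxylate and the free hydroxyl; the Z enol ether (tert-alkyl group trans to the acyl group) is expected from a stabilised phosphonate and a bulky aldehyde.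

**Step 10**
Reactants: 12 (8S,10Z)-8,11-bis(benzyloxy)-3-hydroxy-9,9-dimethyl-12-oxotetradec-10-en-4-ynoic acid
Product: 13 (5E)-5-[(4S,6Z)-4,7-bis(benzyloxy)-1-iodo-5,5-dimethyl-8-oxodec-6-en-1-ylidene]-4-hydroxyoxolan-2-one (C4 epimers)
Conditions: I2, NaHCO3, MeCN, 0 °C, dark
Reagents that add atoms: iodine, II
Why: iodolactonisation of a 4-alkynoic acid; anti addition of iodine and carboxylate in the 5-exo-dig mode gives the E iodo enol lactone and thereby fixes C1 cis to the ring oxygen in the future dienophile.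

**Step 11**
Reactants: 13 (5E)-5-[(4S,6Z)-4,7-bis(benzyloxy)-1-iodo-5,5-dimethyl-8-oxodec-6-en-1-ylidene]-4-hydroxyoxolan-2-one
Product: 14 (5Z)-5-[(5S,7Z)-5,8-bis(benzyloxy)-6,6-dimethyl-9-oxoundec-7-en-2-ylidene]-4-hydroxyoxolan-2-one (C4 epimers)
Conditions: MeZnCl (3 equiv), Pd(PPh3)4 (5 mol %), THF, rt
Reagents that add atoms: methylzinc chloride, C[Zn]Cl
Why: Negishi coupling with retention at the alkenyl iodide places the C10 methyl (C20) trans to the ring oxygen; the organozinc should leave ketone, enone and lactone untouched.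

**Step 12**
Reactants: 14 (5Z)-5-[(5S,7Z)-5,8-bis(benzyloxy)-6,6-dimethyl-9-oxoundec-7-en-2-ylidene]-4-hydroxyoxolan-2-one
Product: 16 (5Z)-5-[(5S,7Z)-5,8-bis(benzyloxy)-6,6-dimethyl-9-oxoundec-7-en-2-ylidene]furan-2(5H)-one, via mesylate 15 (not isolated)
Conditions: MsCl, Et3N, CH2Cl2, −20 °C → rt
Reagents that add atoms: none
Why: mesylation and E1cB elimination (loss of the C12 hydrogen) give the conjugated 5-ylidene-2(5H)-furanone; the exocyclic geometry is not affected and the carbinol centre disappears.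

**Step 13**
Reactants: 16 (5Z)-5-[(5S,7Z)-5,8-bis(benzyloxy)-6,6-dimethyl-9-oxoundec-7-en-2-ylidene]furan-2(5H)-one
Product: 17 (5Z)-5-[(5S,7Z,9Z)-5,8-bis(benzyloxy)-9-(tert-butyldimethylsilyloxy)-6,6-dimethylundeca-7,9-dien-2-ylidene]furan-2(5H)-one
Conditions: TBSOTf (1.1 equiv), Et3N, CH2Cl2, −78 °C; filtration through basic alumina
Reagents that add atoms: tert-butyldimethylsilyl trifluoromethanesulfonate, CC(C)(C)[Si](C)(C)OS(=O)(=O)C(F)(F)F
Why: soft enolisation of the ethyl ketone (silyl triflate and amine), which is silylated much faster than the lactone, should give the Z silyl enol ether; the diene then has the tether and the C8 methyl both in outside positions.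

**Step 14**
Reactants: 17 (5Z)-5-[(5S,7Z,9Z)-5,8-bis(benzyloxy)-9-(tert-butyldimethylsilyloxy)-6,6-dimethylundeca-7,9-dien-2-ylidene]furan-2(5H)-one
Product: 18 3β,6-bis(benzyloxy)-7-(tert-butyldimethylsilyloxy)-8-epi-14,15,16-trinorlabda-6,11-dien-13,9α-olide (5α-H; 8β-methyl; 10β-methyl; ring oxygen α on C9)
Conditions: HNTf2 (10 mol %), CH2Cl2, −78 → −40 °C; Et3N quench
Reagents that add atoms: none
Why: Proposed new method: HNTf2 protodesilylates a trace of 17 to TBSNTf2, which silylates the furanone carbonyl; the benzyl enol ether carbon C5 then adds to the exocyclic C10 of the silyloxyfuryl carbenium ion (vinylogous Mukaiyama–Michael, ring A closing 6-exo through a chair with the C3 benzyloxy group equatorial), and the 2-silyloxyfuran so formed adds through C9 to C8 of the O-benzyl oxocarbenium/silyl enol ether (ring B closing 6-endo), releasing the silyl cation and leaving the C6=C7 enediol diether, so the sum is an intramolecular [4+2]. The closest known reaction type is the triflimide- or silyl-triflimide-catalysed stepwise Diels–Alder reaction of hindered 2-silyloxydienes with tetrasubstituted enones that builds vicinal quaternary carbons, together with thermal Diels–Alder additions to the exocyclic alkene of 5-ylidene-2(5H)-furanones; the polarity is matched because the oxygen on C6 makes C5 the nucleophilic terminus and the lactone makes C10 the electrophilic one. C9 and C10 follow from the Z alkene geometry (C1 cis to the ring oxygen) in the compact endo-type arrangement with C11=C12 under the diene, which puts the C10 methyl and C11 on the β face and the ring oxygen α (axial) on a trans-fused decalin, and C5 (H α) follows from the same arrangement. C8 takes its methyl on the β face because the methyl is the outside substituent of the Z silyl enol ether; this centre is corrected in step 19. The step needs π-facial selectivity, which the equatorial C3 substituent should provide and the low temperature should sharpen, and endo rather than exo closure, which the attraction between the forming silyloxyfuran and the oxocarbenium unit favours.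

**Step 15**
Reactants: 18 3β,6-bis(benzyloxy)-7-(tert-butyldimethylsilyloxy)-8-epi-14,15,16-trinorlabda-6,11-dien-13,9α-olide
Product: 19 3β,6-bis(benzyloxy)-7-(tert-butyldimethylsilyloxy)-8-epi-14,15,16-trinorlabd-6-en-13,9α-olide
Conditions: H2 (1 atm), RhCl(PPh3)3 (5 mol %), benzene, rt
Reagents that add atoms: none
Why: homogeneous hydrogenation reduces the disubstituted butenolide alkene but neither the tetrasubstituted enediol diether nor the benzyl ethers.

**Step 16**
Reactants: 19 3β,6-bis(benzyloxy)-7-(tert-butyldimethylsilyloxy)-8-epi-14,15,16-trinorlabd-6-en-13,9α-olide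
Product: 21 methyl 3β,6-bis(benzyloxy)-7-(tert-butyldimethylsilyloxy)-9α,13-epoxy-8-epi-16-norlabda-6,13-dien-15-oate (E/Z mixture at C13=C14), via hemiketal 20 (not isolated)
Conditions: LiN(i-Pr)2, MeOAc, THF, −78 °C; AcOH; then MsCl, Et3N, CH2Cl2, 0 °C → rt
Reagents that add atoms: methyl acetate, CC(=O)OC
Why: Claisen-type addition of the ester enolate to the γ-lactone stops at the hemiketal, and mesylation/elimination under basic conditions gives the exocyclic enol ether ester without exposing the enediol diether to acid; both alkene isomers converge in step 18.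

**Step 17**
Reactants: 21 methyl 3β,6-bis(benzyloxy)-7-(tert-butyldimethylsilyloxy)-9α,13-epoxy-8-epi-16-norlabda-6,13-dien-15-oate
Product: 22 methyl 3β,6β-bis(benzyloxy)-9α,13-epoxy-7-oxo-8-epi-16-norlabd-13-en-15-oate
Conditions: Bu4NF (1.1 equiv), AcOH (3 equiv), THF, −78 → 0 °C
Reagents that add atoms: none
Why: fluoride cleaves the silyl enol ether, and because O6 is benzylated the enol can ketonise only by protonation at C6; this should occur from the α face (the β face is screened by the axial C4 and C10 methyls) and give the 7-ketone with the 6β-benzyloxy group.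

**Step 18**
Reactants: 22 methyl 3β,6β-bis(benzyloxy)-9α,13-epoxy-7-oxo-8-epi-16-norlabd-13-en-15-oate
Product: 24 (13R)-3β,6β-bis(benzyloxy)-9α,13-epoxy-7-oxo-8-epi-labdan-15,16-olide, via hydroxy ester 23 (not isolated)
Conditions: MeOH (10 equiv), [Ir(dF(CF3)ppy)2(dtbbpy)]PF6 (1 mol %), quinuclidine (10 mol %), Bu4N(H2PO4) (25 mol %), MeCN, blue LEDs, rt
Reagents that add atoms: methanol, CO
Why: Giese-type addition of the hydroxymethyl radical (from methanol by hydrogen-atom transfer under photoredox conditions) to the β-carbon of the β-alkoxyacrylate, then lactonisation; the radical should approach C13 on the oxolane face syn to C8, which carries only hydrogen on its α side at this stage, and anti to the C1 methylene of ring A, so that C16 ends cis to C8 (13R).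

**Step 19**
Reactants: 24 (13R)-3β,6β-bis(benzyloxy)-9α,13-epoxy-7-oxo-8-epi-labdan-15,16-olide
Product: 25 (13R)-3β,6β-bis(benzyloxy)-9α,13-epoxy-7-oxolabdan-15,16-olide (8α-methyl)
Conditions: DBU (0.5 equiv), toluene, rt → 40 °C, monitored
Reagents that add atoms: none
Why: base-mediated equilibration through the C7–C8 enolate should relieve the syn-diaxial C8-methyl/C10-methyl interaction and place the methyl equatorial (8α); C6 should be spared because reprotonation of its enolate from the open α face returns the same configuration.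

**Step 20**
Reactants: 25 (13R)-3β,6β-bis(benzyloxy)-9α,13-epoxy-7-oxolabdan-15,16-olide
Product: 26 (13R)-3β,6β-dihydroxy-9α,13-epoxy-7-oxolabdan-15,16-olide
Conditions: H2 (1–3 atm), Pd(OH)2/C, EtOAc, rt
Reagents that add atoms: none
Why: hydrogenolysis of both benzyl ethers; the hindered ketone and the lactone are inert and no stereocentre is affected.

**Step 21**
Reactants: 26 (13R)-3β,6β-dihydroxy-9α,13-epoxy-7-oxolabdan-15,16-olide
Product: 27 (13R)-3β-acetoxy-6β-hydroxy-9α,13-epoxy-7-oxolabdan-15,16-olide (CNP0325396.1)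
Conditions: Ac2O (1.5 equiv), pyridine, 0 °C → rt
Reagents that add atoms: acetic anhydride, CC(=O)OC(C)=O
Why: selective acylation of the equatorial C3 hydroxyl; the axial 6β-hydroxyl, flanked by two syn-axial methyls and the carbonyl, should react far more slowly.

**Compound list**
1 | benzyl chloromethyl ether | ClCOCc1ccccc1 | starting material
2 | triethyl phosphite | CCOP(OCC)OCC | starting material
3 | diethyl [(benzyloxy)methyl]phosphonate | CCOP(=O)(COCc1ccccc1)OCC | intermediate
4 | diethyl [1-(benzyloxy)-2-oxobutyl]phosphonate (racemic) | CCOP(=O)(OCC)C(OCc1ccccc1)C(=O)CC | intermediate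
5 | pent-4-yn-1-ol | C#CCCCO | starting material
6 | pent-4-ynal | C#CCCC=O | intermediate
7 | (S)-3,3-dimethyloct-1-en-7-yn-4-ol | C=CC(C)(C)[C@@H](O)CCC#C | intermediate
8 | (S)-4-(benzyloxy)-3,3-dimethyloct-1-en-7-yne | C=CC(C)(C)[C@@H](OCc1ccccc1)CCC#C | intermediate
9 | (S)-6-(benzyloxy)-7,7-dimethylnon-8-en-2-ynal | C=CC(C)(C)[C@@H](OCc1ccccc1)CCC#CC=O | intermediate
10 | (8S)-8-(benzyloxy)-3-hydroxy-9,9-dimethylundec-10-en-4-ynoic acid (C3 epimers) | C=CC(C)(C)[C@@H](OCc1ccccc1)CCC#CC(O)CC(=O)O | intermediate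
11 | (8S)-8-(benzyloxy)-3-hydroxy-9,9-dimethyl-10-oxodec-4-ynoic acid (C3 epimers) | O=CC(C)(C)[C@@H](OCc1ccccc1)CCC#CC(O)CC(=O)O | intermediate
12 | (8S,10Z)-8,11-bis(benzyloxy)-3-hydroxy-9,9-dimethyl-12-oxotetradec-10-en-4-ynoic acid (C3 epimers) | CCC(=O)/C(OCc1ccccc1)=C/C(C)(C)[C@@H](OCc1ccccc1)CCC#CC(O)CC(=O)O | intermediate
13 | (5E)-5-[(4S,6Z)-4,7-bis(benzyloxy)-1-iodo-5,5-dimethyl-8-oxodec-6-en-1-ylidene]-4-hydroxyoxolan-2-one (C4 epimers) | CCC(=O)/C(OCc1ccccc1)=C/C(C)(C)[C@@H](OCc1ccccc1)CC/C(I)=C1\OC(=O)CC1O | intermediate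
14 | (5Z)-5-[(5S,7Z)-5,8-bis(benzyloxy)-6,6-dimethyl-9-oxoundec-7-en-2-ylidene]-4-hydroxyoxolan-2-one (C4 epimers) | CCC(=O)/C(OCc1ccccc1)=C/C(C)(C)[C@@H](OCc1ccccc1)CC/C(C)=C1\OC(=O)CC1O | intermediate
15 | methanesulfonate of 14 at the ring hydroxyl (not isolated) | CCC(=O)/C(OCc1ccccc1)=C/C(C)(C)[C@@H](OCc1ccccc1)CC/C(C)=C1\OC(=O)CC1OS(C)(=O)=O | intermediate
16 | (5Z)-5-[(5S,7Z)-5,8-bis(benzyloxy)-6,6-dimethyl-9-oxoundec-7-en-2-ylidene]furan-2(5H)-one | CCC(=O)/C(OCc1ccccc1)=C/C(C)(C)[C@@H](OCc1ccccc1)CC/C(C)=C1\OC(=O)C=C1 | intermediate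
17 | (5Z)-5-[(5S,7Z,9Z)-5,8-bis(benzyloxy)-9-(tert-butyldimethylsilyloxy)-6,6-dimethylundeca-7,9-dien-2-ylidene]furan-2(5H)-one | C/C=C(O[Si](C)(C)C(C)(C)C)/C(OCc1ccccc1)=C/C(C)(C)[C@@H](OCc1ccccc1)CC/C(C)=C1\OC(=O)C=C1 | intermediate
18 | 3β,6-bis(benzyloxy)-7-(tert-butyldimethylsilyloxy)-8-epi-14,15,16-trinorlabda-6,11-dien-13,9α-olide | O(Cc1ccccc1)[C@H]2CC[C@@]3(C)[C@@H](C(OCc4ccccc4)=C(O[Si](C)(C)C(C)(C)C)[C@H](C)[C@]35C=CC(=O)O5)C2(C)C | intermediate
19 | 3β,6-bis(benzyloxy)-7-(tert-butyldimethylsilyloxy)-8-epi-14,15,16-trinorlabd-6-en-13,9α-olide | O(Cc1ccccc1)[C@H]2CC[C@@]3(C)[C@@H](C(OCc4ccccc4)=C(O[Si](C)(C)C(C)(C)C)[C@H](C)[C@]35CCC(=O)O5)C2(C)C | intermediate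
20 | methyl 3β,6-bis(benzyloxy)-7-(tert-butyldimethylsilyloxy)-9α,13-epoxy-13-hydroxy-8-epi-16-norlabd-6-en-15-oate (hemiketal, C13 mixture, not isolated) | O(Cc1ccccc1)[C@H]2CC[C@@]3(C)[C@@H](C(OCc4ccccc4)=C(O[Si](C)(C)C(C)(C)C)[C@H](C)[C@]35CCC(O)(CC(=O)OC)O5)C2(C)C | intermediate
21 | methyl 3β,6-bis(benzyloxy)-7-(tert-butyldimethylsilyloxy)-9α,13-epoxy-8-epi-16-norlabda-6,13-dien-15-oate (E/Z mixture) | O(Cc1ccccc1)[C@H]2CC[C@@]3(C)[C@@H](C(OCc4ccccc4)=C(O[Si](C)(C)C(C)(C)C)[C@H](C)[C@]35CCC(=CC(=O)OC)O5)C2(C)C | intermediate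
22 | methyl 3β,6β-bis(benzyloxy)-9α,13-epoxy-7-oxo-8-epi-16-norlabd-13-en-15-oate (E/Z mixture) | O(Cc1ccccc1)[C@H]2CC[C@@]3(C)[C@@H]([C@H](OCc4ccccc4)C(=O)[C@H](C)[C@]35CCC(=CC(=O)OC)O5)C2(C)C | intermediate
23 | methyl (13R)-3β,6β-bis(benzyloxy)-9α,13-epoxy-16-hydroxy-7-oxo-8-epi-labdan-15-oate (not isolated) | O(Cc1ccccc1)[C@H]2CC[C@@]3(C)[C@@H]([C@H](OCc4ccccc4)C(=O)[C@H](C)[C@]35CC[C@](CO)(CC(=O)OC)O5)C2(C)C | intermediate
24 | (13R)-3β,6β-bis(benzyloxy)-9α,13-epoxy-7-oxo-8-epi-labdan-15,16-olide | O(Cc1ccccc1)[C@H]2CC[C@@]3(C)[C@@H]([C@H](OCc4ccccc4)C(=O)[C@H](C)[C@]35CC[C@@]6(COC(=O)C6)O5)C2(C)C | intermediate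
25 | (13R)-3β,6β-bis(benzyloxy)-9α,13-epoxy-7-oxolabdan-15,16-olide | O(Cc1ccccc1)[C@H]2CC[C@@]3(C)[C@@H]([C@H](OCc4ccccc4)C(=O)[C@@H](C)[C@]35CC[C@@]6(COC(=O)C6)O5)C2(C)C | intermediate
26 | (13R)-3β,6β-dihydroxy-9α,13-epoxy-7-oxolabdan-15,16-olide | O[C@H]2CC[C@@]3(C)[C@@H]([C@H](O)C(=O)[C@@H](C)[C@]35CC[C@@]6(COC(=O)C6)O5)C2(C)C | intermediate
27 | (13R)-3β-acetoxy-6β-hydroxy-9α,13-epoxy-7-oxolabdan-15,16-olide (CNP0325396.1) | CC(=O)O[C@H]1CC[C@@]2(C)[C@@H]([C@H](O)C(=O)[C@@H](C)[C@]23CC[C@@]2(COC(=O)C2)O3)C1(C)C | target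

**Totals**
Total step count: 21. Longest linear sequence: 19 steps (steps 3–21); steps 1–2 are a two-step branch to phosphonate 4.

**Steps most likely to fail**

Step 14 (proposed new method). The acid-triggered process may be diverted before the first C–C bond forms: protodesilylation of the dienol ether, or loss of a proton (C1 or C20) from the silylated furanone to give a 2-silyloxy-5-alkenylfuran; facial discrimination by the remote C3 centre may also be poor. The fallback uses known chemistry, a thermal concerted intramolecular Diels–Alder addition of a 2-silyloxydiene to the exocyclic alkene of a 5-ylidene-2(5H)-furanone, with the dienophile released only in the reaction flask. It sets out from 14. Acetylation (Ac2O, pyridine, 0 °C) gives the ring acetate F1; TBSOTf/Et3N at −78 °C converts the ethyl ketone into the acetoxy dienol ether F2. Heating F2 in toluene with Et3N and N,O-bis(trimethylsilyl)acetamide (110 °C, then 170 °C, sealed tube) eliminates acetic acid to give 17 in the flask, which should close through the endo transition state, stereospecifically with respect to both alkene geometries. The fallback comes back to the route at 18.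

Step 18. Addition of the nucleophilic radical to the fully substituted β-carbon may be slower than its reduction or dimerisation, and the facial bias at C13 may be insufficient. The fallback replaces the intermolecular radical addition by a [2,3]-sigmatropic delivery of the hydroxymethyl group and sets out from 21. Reduction with i-Bu2AlH (−78 °C) gives the allylic alcohol F3; KH and Bu3SnCH2I give the stannylmethyl ether F4. Tin–lithium exchange (n-BuLi, THF, −78 °C) triggers the Still variant of the [2,3]-Wittig rearrangement, which places CH2OH on C13 from the same open face and gives the 13-vinyl carbinol F5. Hydroboration (9-BBN, then NaBO3) gives the diol F6; Ag2CO3 on Celite (benzene, reflux) oxidises the less hindered primary alcohol and closes the lactone F7. Bu4NF/AcOH as in step 17 then unveils the ketone, and the fallback comes back to the route at 24.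

Step 19. The base may also epimerise C6, or trigger β-elimination (opening of the oxolane at C9 from the C8 enolate, or of the C13–O bond from the lactone enolate, which would scramble C13). The fallback moves the epimerisation to the end and runs it under acid on the free ketol; it sets out from 24. Hydrogenolysis (H2, Pd(OH)2/C, EtOAc) gives the 8-epi diol F8, and Ac2O/pyridine gives the 8-epi acetate F9. Treatment of F9 with p-TsOH (cat.) in CHCl3 at 40 °C enolises the ketone toward C8 without enolising the lactone, and the axial 6β-hydroxyl can relay the proton to the β face of C8. The fallback comes back to the route at 27.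

**Further compounds**
F1 | step 14 | (5Z)-4-acetoxy-5-[(5S,7Z)-5,8-bis(benzyloxy)-6,6-dimethyl-9-oxoundec-7-en-2-ylidene]oxolan-2-one | CCC(=O)/C(OCc1ccccc1)=C/C(C)(C)[C@@H](OCc1ccccc1)CC/C(C)=C1\OC(=O)CC1OC(C)=O
F2 | step 14 | (5Z)-4-acetoxy-5-[(5S,7Z,9Z)-5,8-bis(benzyloxy)-9-(tert-butyldimethylsilyloxy)-6,6-dimethylundeca-7,9-dien-2-ylidene]oxolan-2-one | C/C=C(O[Si](C)(C)C(C)(C)C)/C(OCc1ccccc1)=C/C(C)(C)[C@@H](OCc1ccccc1)CC/C(C)=C1\OC(=O)CC1OC(C)=O
F3 | step 18 | 3β,6-bis(benzyloxy)-7-(tert-butyldimethylsilyloxy)-9α,13-epoxy-8-epi-16-norlabda-6,13-dien-15-ol | O(Cc1ccccc1)[C@H]2CC[C@@]3(C)[C@@H](C(OCc4ccccc4)=C(O[Si](C)(C)C(C)(C)C)[C@H](C)[C@]35CCC(=CCO)O5)C2(C)C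
F4 | step 18 | (tributylstannyl)methyl ether of F3 | O(Cc1ccccc1)[C@H]2CC[C@@]3(C)[C@@H](C(OCc4ccccc4)=C(O[Si](C)(C)C(C)(C)C)[C@H](C)[C@]35CCC(=CCOC[Sn](CCCC)(CCCC)CCCC)O5)C2(C)C
F5 | step 18 | (13R)-3β,6-bis(benzyloxy)-7-(tert-butyldimethylsilyloxy)-9α,13-epoxy-8-epi-labda-6,14-dien-16-ol | O(Cc1ccccc1)[C@H]2CC[C@@]3(C)[C@@H](C(OCc4ccccc4)=C(O[Si](C)(C)C(C)(C)C)[C@H](C)[C@]35CC[C@](CO)(C=C)O5)C2(C)C
F6 | step 18 | (13R)-3β,6-bis(benzyloxy)-7-(tert-butyldimethylsilyloxy)-9α,13-epoxy-8-epi-labd-6-ene-15,16-diol | O(Cc1ccccc1)[C@H]2CC[C@@]3(C)[C@@H](C(OCc4ccccc4)=C(O[Si](C)(C)C(C)(C)C)[C@H](C)[C@]35CC[C@](CO)(CCO)O5)C2(C)C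
F7 | step 18 | (13R)-3β,6-bis(benzyloxy)-7-(tert-butyldimethylsilyloxy)-9α,13-epoxy-8-epi-labd-6-en-15,16-olide | O(Cc1ccccc1)[C@H]2CC[C@@]3(C)[C@@H](C(OCc4ccccc4)=C(O[Si](C)(C)C(C)(C)C)[C@H](C)[C@]35CC[C@@]6(COC(=O)C6)O5)C2(C)C
F8 | step 19 | (13R)-3β,6β-dihydroxy-9α,13-epoxy-7-oxo-8-epi-labdan-15,16-olide | O[C@H]2CC[C@@]3(C)[C@@H]([C@H](O)C(=O)[C@H](C)[C@]35CC[C@@]6(COC(=O)C6)O5)C2(C)C
F9 | step 19 | (13R)-3β-acetoxy-6β-hydroxy-9α,13-epoxy-7-oxo-8-epi-labdan-15,16-olide | CC(=O)O[C@H]1CC[C@@]2(C)[C@@H]([C@H](O)C(=O)[C@H](C)[C@]23CC[C@@]2(COC(=O)C2)O3)C1(C)C
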